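The numbers of this flask belong to no real substance; the flask was simulated.

In a one-step world Z goes to E and your quick number is a clock reading, but here Z has a second exit.

    2 Z → Z2 (k1 = 0.340 M⁻¹ s⁻¹, Ea1 = 49.0 kJ mol⁻¹)
    Z → E (k2 = 0.0198 s⁻¹, Ea2 = 87.0 kJ mol⁻¹)
    X ⇌ E, rate k3*(cs3 - [E]) while solid is left; crystals form when [E] > cs3 (cs3 = 9.2 mM, k3 = 0.548 s⁻¹)
    (constants at 90 °C)

common to all: Z 0.20 M; time 25 s

| flask | temperature | remark |
|---|---|---|
| amber | 90 °C |  |
| red |  | at 120 °C until 5.0 s, from then on at 60 °C |
| green | 120 °C |  |
| ochre | 60 °C |  |

* the flask that comes out highest in amount of E, in percent of the Z charged, or "all alike" when all lie within 1.5 percentage points (amber / red / green / ochre / all alike)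
* E at the end, in percent of the Z charged, amber
* E at the end, in percent of the Z charged, red
* E at the end, in percent of the Z charged, green
* E at the end, in percent of the Z charged, ochre

- percent here means Z units held: one Z2 counts as two
- what is said of E includes X
- a step written with two of one species runs at k times the square of its concentration and takes two of it each time
- X is a solid; its amount is given per volume of the solution
- the list of constants is for 90 °C, to be carried to other temperatures by the activation energies

You asked for a quick number on these flasks, with the hunch that heat favours E; I reckon that through the way Z divides between its exits. Neither step that uses Z has E or X on its left, and X is counted inside E, so I leave the crystals out.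

Write the balance of Z in fractions of the charge, with f the part left: ring closure takes a times f, and the dimer takes b times f squared, where a is the ring constant and b is 2 times the dimer constant times the charge. At 120 °C a is 0.178 s⁻¹ and the dimer constant is 1.17 M⁻¹ s⁻¹, so the split s, the ratio a/b and the f at which both exits run level (a selectivity factor), is 0.380. E takes the share s/(s+f) of each bit of Z lost, which integrates to E = s ln((1+s)/(f+s)), while the balance gives f/(f+s) = exp(−at)/(1+s).

Green at 25 s then has f 0.00321 and E 0.487. Red shares that s up to 5.0 s, reaching f 0.161 and E 0.356. At 60 °C red has a 0.00148 s⁻¹ and dimer constant 0.0789 M⁻¹ s⁻¹, so s falls to 0.0469, f creeps to 0.142, and red ends at E 0.361. Amber, with s 0.146 and f 0.166, gives 0.190. Ochre, with f 0.543, gives 0.0269. So green comes out higher than the other flasks.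

The forecast named green highest, with amber 19%, red 36.1%, green 48.7% and ochre 2.7%, on the ground that “the higher activation energy of ring closure favours E when hot”.

The flasks give green highest, with amber 19.0%, red 36.1%, green 48.7% and ochre 2.69%. Green has 0.321% of its Z left at 25.0 s, and that f with s 0.380 gives E 0.487. At a fixed temperature the split falls as the charge rises, so the neighbour of red charged with 0.80 M of Z has s 0.0951 while hot. Taken with that s throughout, its 4.8% of Z left gives E 0.194, and that neighbour holds 18.9% as E.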